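Locants: ring A (enedione) = C1–C2(=O)–C3=C4–C5(=O)–C6; ring C (cyclohexene) = C1–C6–C7H=C8(CH3)–C9H2–C10H; ring B (five-membered) = C1–C6–C16–C11–C10; ring D (hydroquinone) = C11–C16. C1 carries the prenyl group.
Enabling feature: ring C is a cyclohexene that shares the C1–C6 bond with ring A and has its alkene at C7=C8. It therefore reads as the adduct of a C6=C7–C8=C9 diene and a C10=C1 dienophile already linked through C2–C3=C4–C5.
Cuts, in retrosynthetic order: hydroquinone to its dimethyl ether; C6–C16 (ring B); C1–C6 and C9–C10 in one operation (rings A and C); the C2/C5 carbonyl pair back to a furan; C6=C7; C1–C2; C10–C11; C1–CH2(prenyl).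
Forward order: the C10≡C1 unit is prenylated and cis-diborylated. Two Suzuki couplings put ring D on C10 and a furan (C2–C5) on C1, an olefination adds C6–C9, and the furan is opened to the Z-enedione. Rings A and C then close together, ring B follows, and ring D is unmasked last.
Stereochemistry: syn-diboration places the aryl group cis to the future C2 acyl group, and the suprafacial cycloaddition turns this into the C1/C10 relationship. A chiral oxazaborolidinium ion sets the absolute sense. C6 is fixed because the C10-bound arene can reach only one face of the planar enolate.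

Key step: step 8

Assumption: existing models do not safely predict the sense of induction on this new substrate class, so the route is written for the catalyst enantiomer that gives the drawn configuration; both mirror-image forms are equally available.

Step 1
Reactants: 1 prenyl bromide (1-bromo-3-methylbut-2-ene); 2 ethynylmagnesium bromide
Product: 3 5-methylhex-4-en-1-yne
Conditions: CuCl (5 mol %), THF, 0 → 40 °C, 2 in excess; distillation
Reagents that add atoms: none
Why: Copper-catalysed allylic substitution of an alkynyl Grignard reagent is the classical entry to skipped 1,4-enynes, attack at the unhindered CH2 terminus of 1 gives the linear product, and the excess of 2 suppresses double allylation.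

Step 2
Reactants: 3 5-methylhex-4-en-1-yne
Product: 4 cis-1,2-bis(pinacolatoboryl)-5-methylhexa-1,4-diene (both boryl groups on the same side of C10=C1; E by the sequence rule)
Conditions: Pt(PPh3)4 (3 mol %), DMF, 80 °C
Reagents that add atoms: bis(pinacolato)diboron, CC1(C)OB(OC1(C)C)B1OC(C)(C)C(C)(C)O1
Why: Platinum-catalysed diboration of a terminal alkyne is a strict syn addition that ignores the trisubstituted alkene, so both boron atoms end on the same side of C10=C1 and the later aryl/acyl cis relationship is laid down here.

Step 3
Reactants: 5 2-bromo-1,4-dimethoxybenzene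
Product: 7 2-bromo-3-iodo-1,4-dimethoxybenzene, via aryllithium 6 (not isolated)
Conditions: LiN(i-Pr)2, THF, −78 °C; then I2, −78 °C → rt
Reagents that add atoms: iodine, [I][I]
Why: Directed ortho-metalation removes the most acidic ring proton, the one flanked by bromine and methoxy, the amide base does not exchange the bromine, and iodine traps 6 at −78 °C before LiBr can be lost.

Step 4
Reactants: 4 cis-diboryl diene; 7 2-bromo-3-iodo-1,4-dimethoxybenzene
Product: 8 2-[(1E)-1-(2-bromo-3,6-dimethoxyphenyl)-5-methylhexa-1,4-dien-2-yl]-4,4,5,5-tetramethyl-1,3,2-dioxaborolane (aryl cis to boron)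
Conditions: PdCl2(dppf) (dppf = 1,1′-bis(diphenylphosphino)ferrocene, 5 mol %), K2CO3, THF/H2O, 55 °C, slight excess of 4
Reagents that add atoms: none
Why: This Suzuki–Miyaura coupling is selective twice over, because zerovalent palladium inserts into C–I long before C–Br and the terminal C–B bond of a 1,2-diborylalkene transmetalates before the hindered internal one, and it proceeds with retention so that the aryl group stays cis to the remaining boron.

Step 5
Reactants: 8 alkenyl boronate; 9 5-bromofuran-2-carbaldehyde
Product: 10 5-[(1Z)-1-(2-bromo-3,6-dimethoxyphenyl)-5-methylhexa-1,4-dien-2-yl]furan-2-carbaldehyde (aryl cis to furyl)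
Conditions: Pd(PPh3)4 (5 mol %), Cs2CO3, 1,4-dioxane/H2O, 70 °C, dark
Reagents that add atoms: none
Why: A second Suzuki–Miyaura coupling with retention puts the furan (C2–C5) on C1 cis to the aryl group, and the formyl-activated 2-bromofuran undergoes oxidative addition far more readily than the electron-rich di-ortho-substituted aryl bromide, which is thereby saved for step 9.

Step 6
Reactants: 10 furan aldehyde; 11 diethyl (2-methylallyl)phosphonate
Product: 13 2-[(1Z)-1-(2-bromo-3,6-dimethoxyphenyl)-5-methylhexa-1,4-dien-2-yl]-5-[(1E)-3-methylbuta-1,3-dien-1-yl]furan, via lithiated phosphonate 12 (not isolated)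
Conditions: 11, n-BuLi, THF, −78 °C; hexamethylphosphoric triamide (HMPA); then 10, −78 °C → rt
Reagents that add atoms: none
Why: Horner–Wadsworth–Emmons olefination with an α-lithiated allylic phosphonate in the presence of HMPA is an established route from aromatic aldehydes to terminal (E)-1,3-dienes, and since all n-BuLi is consumed in forming 12 the aryl bromide and the Z alkene are left alone.

Step 7
Reactants: 13 furan tetraene
Product: 15 (3E,6Z,9Z)-9-[(2-bromo-3,6-dimethoxyphenyl)methylidene]-2,12-dimethyltrideca-1,3,6,11-tetraene-5,8-dione (Z-enedione with aryl cis to the C2 carbonyl), via furan endoperoxide 14 (not isolated)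
Conditions: O2, 5,10,15,20-tetraphenylporphyrin (1 mol %), light > 550 nm, CH2Cl2, −78 °C; lamp off, Me2S, −78 → 0 °C; short neutral silica plug, dark, used at once
Reagents that add atoms: dioxygen, O=O
Why: [4+2] photooxygenation of a 2,5-disubstituted furan followed by sulfide reduction of the endoperoxide is the standard neutral route to cis-enediones, the s-cis-locked electron-rich furan traps singlet oxygen much faster than a trisubstituted alkene or an acyclic diene, the ring hands over C3=C4 as the Z isomer, and long-wavelength light that is switched off before the reduction spares both the Z styrene and the product.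

Step 8
Reactants: 15 Z-enedione tetraene
Product: 16 (4aS,5S,8aR)-5-(2-bromo-3,6-dimethoxyphenyl)-7-methyl-4a-(3-methylbut-2-en-1-yl)-4a,5,6,8a-tetrahydronaphthalene-1,4-dione (cis-fused rings A and C; aryl on C10, C2 on C1 and C5 on C6 all on one face of ring C)
Conditions: 3,3-diphenyl-1-(2-methylphenyl)tetrahydro-1H,3H-pyrrolo[1,2-c][1,3,2]oxazaborole (30 mol %, enantiomer chosen for the configuration of 16), (CF3SO2)2NH (25 mol %), CH2Cl2 (0.005 M), −40 → −10 °C, dark
Reagents that add atoms: none
Why: Proposed new method: the protonated oxazaborolidine binds the C2 carbonyl oxygen, lowers the LUMO of the C10=C1 enone and sets off a concerted, asynchronous [4+2] in which the diene terminus C9 (largest HOMO coefficient, next to methyl-bearing C8 and remote from the C5 acyl group) runs ahead in bonding to the β-carbon C10 while C6 closes onto C1. The closest known reaction types are the thermal or Me2AlCl-promoted type 1 cyclisation of 1,7,9-decatrien-3-ones and the oxazaborolidinium-catalysed cyclisation of 2,7,9-decatrienals; neither has been shown on a cross-conjugated enedione tether or on an α-alkyl-β-aryl enone dienophile, hence the label. Ring C closes as the six-membered cycloadduct proper (C1–C6–C7=C8–C9–C10) and ring A in the same event as the six-membered ring spanned by the four-atom tether C2–C5, whose Z alkene holds C1 and C6 within bonding distance. C1 and C10 are tied to one another by suprafacial addition to the Z dienophile (aryl cis to acyl becomes aryl cis to C2 on ring C) and their absolute sense comes from the catalyst, whose aryl groups screen one face of the bound enone; C6 follows from the endo placement of the C2 carbonyl (cis fusion) and is not critical because step 9 planarises it. The step needs site selectivity for C10=C1 over the more reactive C3=C4 bond, which the tether secures because the diene cannot reach C3=C4 within the molecule and high dilution suppresses the bimolecular path. Binding at the C5 carbonyl is reversible and only deactivates the diene, so turnover should run through the C2-bound complex, and low temperature, darkness and the non-nucleophilic (CF3SO2)2N− counter-ion protect the two Z alkenes.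

Step 9
Reactants: 16 cis-fused adduct
Product: 17 tetracyclic bis(methyl ether) with the C6–C16 bond closed (ring B; 1S,6R,10R in the locants used here; C16 and C11 on one face of ring C together with C2, and C5 and prenyl on the other)
Conditions: Pd(OAc)2 (10 mol %), 2-dicyclohexylphosphino-2′,4′,6′-triisopropylbiphenyl (20 mol %), K3PO4, toluene, 80 °C, degassed
Reagents that add atoms: none
Why: Intramolecular palladium-catalysed α-arylation of a ketone is known to close benzo-fused bridged bicycles and to build quaternary carbons, phosphate suffices to enolise the C6–H that is both α to C5=O and allylic, and because the aryl bromide hangs from C10 on the face of ring C that also carries C2 the six-membered palladacycle can deliver C16 only to that face of planar C6, which sets the third stereocentre whatever the C6 configuration of 16.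

Step 10
Reactants: 17 tetracyclic bis(methyl ether)
Product: 18 ring D quinone (1S,6S,10R in the locants used here; the spatial arrangement is unchanged and the C6 descriptor changes only through priorities)
Conditions: (NH4)2Ce(NO3)6, MeCN/H2O, 0 °C
Reagents that add atoms: water, O
Why: Oxidative demethylation of a 1,4-dimethoxyarene with (NH4)2Ce(NO3)6 starts by electron transfer from the most electron-rich π system, is routinely compatible with prenyl groups and enones at 0 °C, and gives a quinone that cannot tautomerise because C10 is a bridgehead.

Step 11
Reactants: 18 ring D quinone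
Product: 19 CNP0513322.1 (1S,6R,10R in the locants used here)
Conditions: Na2S2O4, EtOAc/H2O, rt, brief shaking under argon
Reagents that add atoms: none
Why: Dithionite reduction of a 1,4-benzoquinone in a two-phase system is immediate at room temperature because it ends in an aromatic ring, whereas the ring A enedione is blocked from aromatising by quaternary C1 and C6 and is not reduced on brief contact, so no stereocentre is touched.

Compound list
1 | prenyl bromide | CC(C)=CCBr | starting material
2 | ethynylmagnesium bromide | C#C[Mg]Br | starting material
3 | 5-methylhex-4-en-1-yne | C#CCC=C(C)C | intermediate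
4 | cis-1,2-bis(pinacolatoboryl)-5-methylhexa-1,4-diene | CC(C)=CC/C(B1OC(C)(C)C(C)(C)O1)=C/B1OC(C)(C)C(C)(C)O1 | intermediate
5 | 2-bromo-1,4-dimethoxybenzene | COc1ccc(OC)c(Br)c1 | starting material
6 | (2-bromo-3,6-dimethoxyphenyl)lithium | COc1ccc(OC)c([Li])c1Br | intermediate (not isolated)
7 | 2-bromo-3-iodo-1,4-dimethoxybenzene | COc1ccc(OC)c(I)c1Br | intermediate
8 | alkenyl boronate, aryl cis to boron | COc1ccc(OC)c(Br)c1/C=C(CC=C(C)C)\B1OC(C)(C)C(C)(C)O1 | intermediate
9 | 5-bromofuran-2-carbaldehyde | O=Cc1ccc(Br)o1 | starting material
10 | 5-[(1Z)-1-(2-bromo-3,6-dimethoxyphenyl)-5-methylhexa-1,4-dien-2-yl]furan-2-carbaldehyde | COc1ccc(OC)c(Br)c1/C=C(CC=C(C)C)\c1ccc(C=O)o1 | intermediate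
11 | diethyl (2-methylallyl)phosphonate | CCOP(=O)(CC(C)=C)OCC | starting material
12 | α-lithiated diethyl (2-methylallyl)phosphonate | [Li]C(C(C)=C)P(=O)(OCC)OCC | intermediate (not isolated)
13 | furan tetraene (Z aryl/furyl alkene, E diene) | COc1ccc(OC)c(Br)c1/C=C(CC=C(C)C)\c1ccc(/C=C/C(C)=C)o1 | intermediate
14 | 1,4-disubstituted 2,3,7-trioxabicyclo[2.2.1]hept-5-ene (furan endoperoxide, racemic, one enantiomer drawn) | COc1ccc(OC)c(Br)c1/C=C(CC=C(C)C)\[C@@]12OO[C@@](/C=C/C(C)=C)(C=C1)O2 | intermediate (not isolated)
15 | (3E,6Z,9Z)-9-[(2-bromo-3,6-dimethoxyphenyl)methylidene]-2,12-dimethyltrideca-1,3,6,11-tetraene-5,8-dione | COc1ccc(OC)c(Br)c1/C=C(CC=C(C)C)\C(=O)/C=C\C(=O)/C=C/C(C)=C | intermediate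
16 | (4aS,5S,8aR)-5-(2-bromo-3,6-dimethoxyphenyl)-7-methyl-4a-prenyl-4a,5,6,8a-tetrahydronaphthalene-1,4-dione | CC(C)=CC[C@@]12C(=O)C=CC(=O)[C@@H]1C=C(C)C[C@@H]2c1c(OC)ccc(OC)c1Br | intermediate
17 | tetracyclic bis(methyl ether) of the target | CC(C)=CC[C@@]12C(=O)C=CC(=O)[C@@]13C=C(C)C[C@@H]2c1c(OC)ccc(OC)c13 | intermediate
18 | ring D quinone | CC(C)=CC[C@@]12C(=O)C=CC(=O)[C@@]13C=C(C)C[C@@H]2C1=C3C(=O)C=CC1=O | intermediate
19 | CNP0513322.1 | CC(C)=CC[C@@]12C(=O)C=CC(=O)[C@@]13C=C(C)C[C@@H]2c1c(O)ccc(O)c13 | target

Total step count: 11. Longest linear sequence: 10 steps (1, 2 and 4 to 11, from prenyl bromide).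

Steps most likely to fail

First, step 8.
- **What may go wrong:** The catalyst may rest on the less hindered and more basic C5 carbonyl. Facial discrimination may be poor because the dienophile offers no α-hydrogen as a second contact point. Acid-induced rotation about C10=C1 or C3=C4 may erode the alkene geometry before cyclisation.
- **Fallback (known chemistry, sets out from 15):** Heating in dilute toluene (110 °C, 2,6-di-tert-butyl-4-methylphenol, dark) runs the uncatalysed type 1 intramolecular Diels–Alder reaction of a trienone. This gives the racemate, that is 16 together with its mirror image ent-16 F1. Preparative chromatography on a cellulose tris(3,5-dimethylphenylcarbamate) phase separates the two, and the route is rejoined at 16. The absolute configuration then comes from resolution instead of catalysis.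

Second, step 9.
- **What may go wrong:** Carbopalladation of the C7=C8 alkene (a rival five-membered closure onto C8) or of the prenyl alkene may outrun capture of the enolate. Binding of zerovalent palladium by the enedione may stall oxidative addition. The base may degrade ring A.
- **Fallback (sets out from 16):** This makes carbopalladation the intended path. 1,8-Diazabicyclo[5.4.0]undec-7-ene in CH2Cl2 at rt moves the alkene into conjugation and gives the cross-conjugated dienedione F2 (C6=C7, methyl on C8 anti to the aryl group). This removes the rival alkene. An intramolecular Heck reaction (Pd(OAc)2, PPh3, K2CO3, MeCN, 80 °C) then adds C16 to C6 in the 5-exo mode and palladium to C7 on the same face. Syn β-hydride elimination of the hydrogen on C8 restores C7=C8, and the route is rejoined at 17.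

Third, step 7.
- **What may go wrong:** Singlet oxygen may also engage the extended furyl-diene chromophore. The endoperoxide may rearrange before it is reduced. A product that holds both a free diene and an unhindered enedione may oligomerise or lose its Z geometry while it is concentrated.
- **Fallback (sets out from 10):** This holds back the terminal alkene of the diene until after the oxidation.
  - Wittig reaction with Ph3P=CHC(O)CH3 (toluene, 80 °C) gives the (E)-enone F3.
  - MeMgBr/CeCl3 (THF, −78 °C) adds in the 1,2 sense to give the tertiary allylic alcohol F4.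
  - Photooxygenation as in step 7 gives the endoperoxide F5, which Me2S reduces in the flask to the hydroxy Z-enedione F6. F6 has no diene and can be purified and stored.
  - Dehydration with Ph2S[OC(CF3)2Ph]2 (CH2Cl2, −20 °C) toward one of the two methyl groups unveils C8=C9. The route is rejoined at 15 directly before step 8.

Further compounds
F1 | step 8 | ent-16, (4aR,5R,8aS)-5-(2-bromo-3,6-dimethoxyphenyl)-7-methyl-4a-prenyl-4a,5,6,8a-tetrahydronaphthalene-1,4-dione | CC(C)=CC[C@]12C(=O)C=CC(=O)[C@H]1C=C(C)C[C@H]2c1c(OC)ccc(OC)c1Br
F2 | step 9 | (4aS,5S,7S)-5-(2-bromo-3,6-dimethoxyphenyl)-7-methyl-4a-prenyl-4a,5,6,7-tetrahydronaphthalene-1,4-dione | CC(C)=CC[C@@]12C(=O)C=CC(=O)C1=C[C@@H](C)C[C@@H]2c1c(OC)ccc(OC)c1Br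
F3 | step 7 | (3E)-4-{5-[(1Z)-1-(2-bromo-3,6-dimethoxyphenyl)-5-methylhexa-1,4-dien-2-yl]furan-2-yl}but-3-en-2-one | COc1ccc(OC)c(Br)c1/C=C(CC=C(C)C)\c1ccc(/C=C/C(C)=O)o1
F4 | step 7 | (3E)-4-{5-[(1Z)-1-(2-bromo-3,6-dimethoxyphenyl)-5-methylhexa-1,4-dien-2-yl]furan-2-yl}-2-methylbut-3-en-2-ol | COc1ccc(OC)c(Br)c1/C=C(CC=C(C)C)\c1ccc(/C=C/C(C)(C)O)o1
F5 | step 7 | endoperoxide of F4 (racemic, one enantiomer drawn) | COc1ccc(OC)c(Br)c1/C=C(CC=C(C)C)\[C@@]12OO[C@@](/C=C/C(C)(C)O)(C=C1)O2
F6 | step 7 | (3E,6Z,9Z)-9-[(2-bromo-3,6-dimethoxyphenyl)methylidene]-2-hydroxy-2,12-dimethyltrideca-3,6,11-triene-5,8-dione | COc1ccc(OC)c(Br)c1/C=C(CC=C(C)C)\C(=O)/C=C\C(=O)/C=C/C(C)(C)O
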